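**Retrosynthetic overview**

1. Target 15 comes from its bis-MOM ether 14 by acetal cleavage in the last step.
2. The strategy rests on ring C, the dihydropyran O1–C2–C3–C4–C4a–C8a. O1, C8a, C4a and C4 come from a ring-A o-quinone methide (13, from o-hydroxybenzyl alcohol 10); C2=C3 is the vinyl group of 3,5-dimethoxystyrene 12. One oxa-[4+2] forms O1–C2 and C3–C4 and sets C2 (R) under a chiral Brønsted acid.
3. Ring C is the only ring formed; ring A comes from phloroglucinol 1 and ring B from 3,5-dimethoxybenzaldehyde 11.
4. 10 comes from aldehyde 9, made by ortho-formylation of the symmetric phenol 7 (both ortho sites equivalent). 7 comes from MOM-directed lithiation and prenylation of the TIPS-capped bis-MOM ether 3; 12 comes from 11 by Wittig methylenation.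

Key step: step 8

Assumption: the sense of induction of the chiral acid on this substrate pair cannot be derived from precedent. The catalyst is defined as the enantiomer that gives the 2R series, as checked in a first run. Locants C2–C8a refer to the chroman skeleton.

**Route**

Step 1
Reactants: 1 phloroglucinol (benzene-1,3,5-triol)
Product: 2 3,5-bis(methoxymethoxy)phenol
Conditions: MOMCl (2.0 equiv), i-Pr2NEt (2.2 equiv), DMF–CH2Cl2, 0 °C to rt; chromatography
Reagents that add atoms: chloromethyl methyl ether (MOMCl), COCCl
Why: O-Alkylation of the phenoxides with MOMCl (Williamson-type ether formation) is statistical on this symmetric triphenol, so two equivalents should give the bis-ether as the main fraction, with the mono- and tris-ethers removed by chromatography and recycled.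

Step 2
Reactants: 2 3,5-bis(methoxymethoxy)phenol
Product: 3 [3,5-bis(methoxymethoxy)phenoxy]tri(propan-2-yl)silane
Conditions: TIPSCl, imidazole, DMF, rt
Reagents that add atoms: chlorotri(propan-2-yl)silane (TIPSCl), CC(C)[Si](Cl)(C(C)C)C(C)C
Why: Silyl ether formation caps the remaining phenol with a bulky, non-coordinating TIPS group, which removes the acidic proton before lithiation and leaves the C–H between the two MOM ethers as the only strongly activated site.

Step 3
Reactants: 3 [3,5-bis(methoxymethoxy)phenoxy]tri(propan-2-yl)silane; 4 prenyl bromide (1-bromo-3-methylbut-2-ene)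
Product: 6 [3,5-bis(methoxymethoxy)-4-(3-methylbut-2-en-1-yl)phenoxy]tri(propan-2-yl)silane, via aryllithium 5 (not isolated)
Conditions: n-BuLi, THF, 0 °C; then CuBr·SMe2 (10 mol%), 4, −78 °C to rt
Reagents that add atoms: none
Why: Directed ortho-metalation places lithium on the carbon flanked by both MOM ethers (para to the silyloxy group, so no silyl migration can follow), and copper-catalysed SN2 alkylation of aryllithium 5 at the primary carbon of the allylic bromide should deliver the linear prenyl group.

Step 4
Reactants: 6 [3,5-bis(methoxymethoxy)-4-(3-methylbut-2-en-1-yl)phenoxy]tri(propan-2-yl)silane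
Product: 7 3,5-bis(methoxymethoxy)-4-(3-methylbut-2-en-1-yl)phenol
Conditions: TBAF, AcOH (1:1), THF, 0 °C to rt
Reagents that add atoms: none
Why: Fluoride-induced desilylation is driven by the strength of the Si–F bond, and the acetic acid buffer protonates the phenoxide as it forms while the MOM acetals and the alkene are untouched.

Step 5
Reactants: 7 3,5-bis(methoxymethoxy)-4-(3-methylbut-2-en-1-yl)phenol
Product: 9 6-hydroxy-2,4-bis(methoxymethoxy)-3-(3-methylbut-2-en-1-yl)benzaldehyde, via chloromagnesium hydroxymethylphenoxide 8 (not isolated)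
Conditions: MgCl2, Et3N, (CH2O)n, MeCN, reflux; then aq. NH4Cl
Reagents that add atoms: paraformaldehyde (reacts as formaldehyde), C=O
Why: Magnesium-mediated ortho-formylation (Casnati–Skattebøl reaction) hydroxymethylates the magnesium phenoxide at one of the two symmetry-equivalent ortho carbons to give 8, which is oxidised in place by hydride transfer to a second formaldehyde, and the basic medium spares the MOM ethers.

Step 6
Reactants: 9 6-hydroxy-2,4-bis(methoxymethoxy)-3-(3-methylbut-2-en-1-yl)benzaldehyde
Product: 10 2-(hydroxymethyl)-3,5-bis(methoxymethoxy)-4-(3-methylbut-2-en-1-yl)phenol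
Conditions: NaBH4, THF–MeOH, 0 °C; pH 7 buffer work-up; used without storage
Reagents that add atoms: none
Why: Hydride reduction of the aldehyde by NaBH4 is chemoselective over the alkene and the acetals, and the electron-rich o-hydroxybenzyl alcohol is kept at neutral pH and taken on directly because it ionises easily.

Step 7
Reactants: 11 3,5-dimethoxybenzaldehyde
Product: 12 3,5-dimethoxystyrene (1-ethenyl-3,5-dimethoxybenzene)
Conditions: Ph3PCH3Br, KOtBu, THF, 0 °C to rt
Reagents that add atoms: methyltriphenylphosphonium bromide, C[P+](c1ccccc1)(c1ccccc1)c1ccccc1.[Br-]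
Why: Wittig methylenation of the non-enolisable aryl aldehyde with the unstabilised ylide generated in the flask should give the terminal alkene cleanly.

Step 8
Reactants: 10 2-(hydroxymethyl)-3,5-bis(methoxymethoxy)-4-(3-methylbut-2-en-1-yl)phenol; 12 3,5-dimethoxystyrene (5 equiv)
Product: 14 (2R)-2-(3,5-dimethoxyphenyl)-5,7-bis(methoxymethoxy)-6-(3-methylbut-2-en-1-yl)-3,4-dihydro-2H-1-benzopyran, via o-quinone methide 13 (not isolated)
Conditions: confined imidodiphosphoric acid HN[P(=O)(O2Ar*)]2 built from two homochiral 3,3′-bis(2,4,6-triethylphenyl)-BINOL units (10 mol%; the enantiomer of the acid that gives the 2R flavan), 5 Å MS, toluene, 0 °C, 10 added slowly by syringe pump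
Reagents that add atoms: none
Why: Proposed new method: the chiral acid dehydrates 10 to the o-quinone methide 13 (the water released is taken up by the molecular sieves), which stays hydrogen-bonded or ion-paired to the chiral imidodiphosphate, and the terminal CH2 of 12 attacks the methide carbon (future C4) while the carbonyl oxygen closes onto the developing benzylic carbon (C2) in an asynchronous inverse-demand oxa-[4+2] cycloaddition. The closest known reaction types are the chiral phosphoric acid catalysed [4+2] additions of o-hydroxybenzyl-alcohol-derived o-quinone methides to hydrogen-bonding styrenes and enamides, the confined-acid intramolecular o-quinone methide cycloaddition with unactivated alkenes and the confined-acid Prins reaction of plain styrenes; new here is the union of a CH2 methide terminus with a styrene that offers no hydrogen-bond handle. Ring C is closed by intermolecular [4+2] cycloaddition, which forms C3–C4 and O1–C2 in one operation. C2 is the only new stereocenter and is controlled by the chiral anion, which is bound at the oxygen that forms the O1–C2 bond, so that one face of the styrene is presented inside the catalyst pocket. Regioselectivity (aryl at C2) follows from polarity, the nucleophilic styrene terminus adding to the electrophilic methide carbon with positive charge developing at the benzylic position. The step also needs chemoselectivity for the styrene over Friedel–Crafts attack by the free C–H of the electron-rich ring A and over the prenyl alkene, which is sought through excess 12, slow addition of 10, low temperature and the narrow pocket that admits a terminal alkene more readily than a flanked arene carbon, while the weak acid leaves the MOM ethers and the prenyl group intact.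

Step 9
Reactants: 14 (2R)-2-(3,5-dimethoxyphenyl)-5,7-bis(methoxymethoxy)-6-(3-methylbut-2-en-1-yl)-3,4-dihydro-2H-1-benzopyran
Product: 15 (2R)-2-(3,5-dimethoxyphenyl)-6-(3-methylbut-2-en-1-yl)-3,4-dihydro-2H-1-benzopyran-5,7-diol
Conditions: aq. HCl (3 M), MeOH, 35 °C, stopped at full conversion
Reagents that add atoms: none
Why: Acid-catalysed acetal exchange with methanol (MOM cleavage) releases both phenols, and under dilute acid at mild temperature the prenyl alkene is expected to resist cyclisation onto the neighbouring phenols while the C2–O1 benzylic ether, whose aryl group has only meta methoxy groups, should not ionise, so the 2R centre is retained.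

**Compound list**

1 | benzene-1,3,5-triol (phloroglucinol) | Oc1cc(O)cc(O)c1 | starting material
2 | 3,5-bis(methoxymethoxy)phenol | COCOc1cc(O)cc(OCOC)c1 | intermediate
3 | [3,5-bis(methoxymethoxy)phenoxy]tri(propan-2-yl)silane | COCOc1cc(O[Si](C(C)C)(C(C)C)C(C)C)cc(OCOC)c1 | intermediate
4 | 1-bromo-3-methylbut-2-ene (prenyl bromide) | CC(C)=CCBr | starting material
5 | [2,6-bis(methoxymethoxy)-4-(triisopropylsilyloxy)phenyl]lithium | [Li]c1c(OCOC)cc(O[Si](C(C)C)(C(C)C)C(C)C)cc1OCOC | intermediate (not isolated)
6 | [3,5-bis(methoxymethoxy)-4-(3-methylbut-2-en-1-yl)phenoxy]tri(propan-2-yl)silane | COCOc1cc(O[Si](C(C)C)(C(C)C)C(C)C)cc(OCOC)c1CC=C(C)C | intermediate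
7 | 3,5-bis(methoxymethoxy)-4-(3-methylbut-2-en-1-yl)phenol | COCOc1cc(O)cc(OCOC)c1CC=C(C)C | intermediate
8 | chloromagnesium 2-(hydroxymethyl)-3,5-bis(methoxymethoxy)-4-(3-methylbut-2-en-1-yl)phenoxide | OCc1c(O[Mg]Cl)cc(OCOC)c(CC=C(C)C)c1OCOC | intermediate (not isolated)
9 | 6-hydroxy-2,4-bis(methoxymethoxy)-3-(3-methylbut-2-en-1-yl)benzaldehyde | O=Cc1c(O)cc(OCOC)c(CC=C(C)C)c1OCOC | intermediate
10 | 2-(hydroxymethyl)-3,5-bis(methoxymethoxy)-4-(3-methylbut-2-en-1-yl)phenol | OCc1c(O)cc(OCOC)c(CC=C(C)C)c1OCOC | intermediate
11 | 3,5-dimethoxybenzaldehyde | COc1cc(OC)cc(C=O)c1 | starting material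
12 | 1-ethenyl-3,5-dimethoxybenzene (3,5-dimethoxystyrene) | C=Cc1cc(OC)cc(OC)c1 | intermediate
13 | 3,5-bis(methoxymethoxy)-6-methylidene-4-(3-methylbut-2-en-1-yl)cyclohexa-2,4-dien-1-one (o-quinone methide) | C=C1C(=O)C=C(OCOC)C(CC=C(C)C)=C1OCOC | intermediate (not isolated)
14 | (2R)-2-(3,5-dimethoxyphenyl)-5,7-bis(methoxymethoxy)-6-(3-methylbut-2-en-1-yl)-3,4-dihydro-2H-1-benzopyran | COc1cc(OC)cc([C@H]2CCc3c(cc(OCOC)c(CC=C(C)C)c3OCOC)O2)c1 | intermediate
15 | (2R)-2-(3,5-dimethoxyphenyl)-6-(3-methylbut-2-en-1-yl)-3,4-dihydro-2H-1-benzopyran-5,7-diol | COc1cc(OC)cc([C@H]2CCc3c(cc(O)c(CC=C(C)C)c3O)O2)c1 | target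

**Totals**

Total step count: 9.
Longest linear sequence: 8 steps (steps 1–6, 8 and 9, from phloroglucinol 1); the styrene branch adds step 7.

**Steps most likely to fail**

Step 8 (the labelled step). Three processes may undercut it. Facial discrimination may be weak because the styrene has no group that binds the catalyst. Ring A may alkylate itself: the free aromatic C–H of 10 or of 14 can attack the methide carbon in a Friedel–Crafts sense and lead to methylene-bridged oligomers. The prenyl alkene may capture the methide in place of the styrene. The fallback uses only known reactions, sets out from aldehyde 9 and returns at 14. Claisen–Schmidt condensation of 9 with commercial 1-(3,5-dimethoxyphenyl)ethan-1-one (KOH, EtOH, rt) should give the enone (2E)-1-(3,5-dimethoxyphenyl)-3-[6-hydroxy-2,4-bis(methoxymethoxy)-3-(3-methylbut-2-en-1-yl)phenyl]prop-2-en-1-one F1. Hydrogenation with RhCl(PPh3)3 and H2 (1 atm, benzene–EtOH) should saturate the conjugated disubstituted alkene and leave the trisubstituted prenyl alkene, giving 1-(3,5-dimethoxyphenyl)-3-[6-hydroxy-2,4-bis(methoxymethoxy)-3-(3-methylbut-2-en-1-yl)phenyl]propan-1-one F2. Noyori-type asymmetric transfer hydrogenation with RuCl[(S,S)-TsDPEN](p-cymene) in HCO2H–Et3N should, by the usual aryl ketone model, give (1S)-1-(3,5-dimethoxyphenyl)-3-[6-hydroxy-2,4-bis(methoxymethoxy)-3-(3-methylbut-2-en-1-yl)phenyl]propan-1-ol F3. Mitsunobu cyclisation (PPh3, DIAD, THF, 0 °C) then lets the phenol displace the activated benzylic oxygen with inversion, which closes O1–C2 and gives the 2R flavan 14.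

Step 9. Protonation of the prenyl alkene may lead to cyclisation onto either flanking phenol (a dimethyldihydropyran ring) or to hydration before both acetals are cleaved. The fallback avoids protic acid altogether, sets out from 14 and returns at 15. Treatment of 14 with TESOTf and 2,2′-bipyridyl (CH2Cl2, 0 °C) should transfer each methoxymethyl group to the bipyridyl nitrogen and silylate the phenolic oxygens under base-buffered conditions, giving (2R)-2-(3,5-dimethoxyphenyl)-6-(3-methylbut-2-en-1-yl)-5,7-bis(triethylsilyloxy)-3,4-dihydro-2H-1-benzopyran F4. Fluoride cleavage of the two aryl silyl ethers (TBAF, AcOH, THF, 0 °C) then gives 15.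

Step 3. The aryl-metal may attack the tertiary end of the allylic bromide (SN2′, reverse-prenyl isomer), or the alkylation may stall through halogen–metal exchange and elimination. The fallback separates C–C bond formation from construction of the trisubstituted alkene, sets out from 3 and returns at 6. Aryllithium 5, generated as in step 3, is quenched with allyl bromide, whose two termini are identical, to give [3,5-bis(methoxymethoxy)-4-(prop-2-en-1-yl)phenoxy]tri(propan-2-yl)silane F5. Cross-metathesis of F5 with excess 2-methylbut-2-ene using the second-generation Grubbs catalyst RuCl2(=CHPh)(H2IMes)(PCy3) (CH2Cl2, 40 °C) should then give 6.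

**Further compounds**

F1 | step 8 | (2E)-1-(3,5-dimethoxyphenyl)-3-[6-hydroxy-2,4-bis(methoxymethoxy)-3-(3-methylbut-2-en-1-yl)phenyl]prop-2-en-1-one | COc1cc(OC)cc(C(=O)/C=C/c2c(O)cc(OCOC)c(CC=C(C)C)c2OCOC)c1
F2 | step 8 | 1-(3,5-dimethoxyphenyl)-3-[6-hydroxy-2,4-bis(methoxymethoxy)-3-(3-methylbut-2-en-1-yl)phenyl]propan-1-one | COc1cc(OC)cc(C(=O)CCc2c(O)cc(OCOC)c(CC=C(C)C)c2OCOC)c1
F3 | step 8 | (1S)-1-(3,5-dimethoxyphenyl)-3-[6-hydroxy-2,4-bis(methoxymethoxy)-3-(3-methylbut-2-en-1-yl)phenyl]propan-1-ol | COc1cc(OC)cc([C@@H](O)CCc2c(O)cc(OCOC)c(CC=C(C)C)c2OCOC)c1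
F4 | step 9 | (2R)-2-(3,5-dimethoxyphenyl)-6-(3-methylbut-2-en-1-yl)-5,7-bis(triethylsilyloxy)-3,4-dihydro-2H-1-benzopyran | COc1cc(OC)cc([C@H]2CCc3c(cc(O[Si](CC)(CC)CC)c(CC=C(C)C)c3O[Si](CC)(CC)CC)O2)c1
F5 | step 3 | [3,5-bis(methoxymethoxy)-4-(prop-2-en-1-yl)phenoxy]tri(propan-2-yl)silane | COCOc1cc(O[Si](C(C)C)(C(C)C)C(C)C)cc(OCOC)c1CC=C
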